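The depside ester is not made by acylation. The ring B C3 methyl, ortho to the depside oxygen O4, is treated as the remnant of a CH2–O tether, and the ring A carbons C1' and C3' as the two identical formyl carbons of a symmetric dialdehyde. One formyl group is tied to O4 and the C3 CH2 as a 2-aryl-4H-1,3-benzodioxine (the precursor). Hydride abstraction from its acetal carbon followed by bromide attack at the benzylic CH2 then turns the acetal carbon into the C1' ester carbonyl on the existing C–O4 bond in one operation; the bromomethyl group left at C3 is reduced to the methyl group.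

Key step: step 5

Numbering used: ring B (methyl benzoate ring) C1 CO2Me, C2 Me, C3 Me, C4 O-acyl, C5 Me, C6 OH; ring A (acyl ring) C1' bearing the ester carbonyl, C2' Me, C3' CHO, C4' OH, C5' Me, C6' OH. Locants inside compound names follow each compound's own nomenclature.

Assumption: the acetal precursor is made and used as the racemate. Its only stereocentre, the acetal carbon, becomes the sp2 ester carbon in the key step, and the target has no stereocentre.

Design remark: the three phenols of the precursor are left unprotected. Each is chelated to a carbonyl group or flanked by two substituents, and both rings are fully substituted. Removing O-acyl groups would need base or nucleophiles that endanger the salicylate-type depside ester, and benzyl ethers would compete as hydride donors in the key step. The key step is instead run cold, with a hindered pyridine as proton trap, and bromide is added only after the hydride transfer.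

Step 1
Reactants: 1 2,5-dimethylresorcinol (2,5-dimethylbenzene-1,3-diol); 2 dichloromethyl methyl ether
Product: 3 4,6-dihydroxy-2,5-dimethylbenzene-1,3-dicarbaldehyde (symmetric: CHO at C1 and C3, methyl at C2 between them, OH at C4 and C6, methyl at C5 between the hydroxyls)
Conditions: 2 (4 equiv), TiCl4 (5 equiv), CH2Cl2, 0 °C → rt; then 1 M aq. HCl, 0 °C
Reagents that add atoms: dichloromethyl methyl ether (2), COC(Cl)Cl; water, O
Why: Twofold Rieche formylation, in which the titanium phenoxide directs the chloro(methoxy)methyl cation to the only two free ring carbons, each ortho to one hydroxyl and para to the other, and aqueous hydrolysis of the α-chloro ethers releases both formyl groups.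

Step 2
Reactants: 4 methyl 2,4-dihydroxy-3,6-dimethylbenzoate; 2 dichloromethyl methyl ether
Product: 5 methyl 5-formyl-2,4-dihydroxy-3,6-dimethylbenzoate
Conditions: 2 (2 equiv), TiCl4 (3 equiv), CH2Cl2, 0 °C → rt; then 1 M aq. HCl, 0 °C
Reagents that add atoms: dichloromethyl methyl ether (2), COC(Cl)Cl; water, O
Why: Rieche formylation at C5, the single unsubstituted ring carbon, which is ortho to the 4-OH and para to the 2-OH, so no regiochemical question arises.

Step 3
Reactants: 5 methyl 5-formyl-2,4-dihydroxy-3,6-dimethylbenzoate
Product: 6 methyl 2,4-dihydroxy-5-(hydroxymethyl)-3,6-dimethylbenzoate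
Conditions: NaBH4 (1.0 equiv), THF/MeOH, 0 °C; sat. aq. NH4Cl
Reagents that add atoms: none
Why: Chemoselective NaBH4 reduction of an aryl aldehyde beside a methyl ester, kept cold and quenched at near-neutral pH so that the salicyl-type alcohol is not carried on to the methyl compound through a quinone methide.

Step 4
Reactants: 6 methyl 2,4-dihydroxy-5-(hydroxymethyl)-3,6-dimethylbenzoate; 3 4,6-dihydroxy-2,5-dimethylbenzene-1,3-dicarbaldehyde
Product: 7 methyl 2-(3-formyl-4,6-dihydroxy-2,5-dimethylphenyl)-7-hydroxy-5,8-dimethyl-4H-1,3-benzodioxine-6-carboxylate (racemic at the acetal carbon C2)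
Conditions: 3 (3 equiv), PPTS (0.1 equiv), PhH, reflux, Soxhlet with 4 Å MS; excess 3 recovered
Reagents that add atoms: none
Why: Acid-catalysed dehydrative acetalization of a salicyl alcohol with an aryl aldehyde closes the six-membered 4H-1,3-benzodioxine through the only phenol ortho to the CH2OH group, the excess of the symmetric dialdehyde (either formyl group is equivalent) suppresses the bis-acetal, the fully substituted rings exclude Friedel–Crafts benzylation, and the acetal stereocentre forms as a racemate that is erased in step 5.

Step 5
Reactants: 7 methyl 2-(3-formyl-4,6-dihydroxy-2,5-dimethylphenyl)-7-hydroxy-5,8-dimethyl-4H-1,3-benzodioxine-6-carboxylate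
Product: 9 methyl 3-(bromomethyl)-4-[(3-formyl-4,6-dihydroxy-2,5-dimethylbenzoyl)oxy]-6-hydroxy-2,5-dimethylbenzoate, via benzodioxinium tetrafluoroborate 8 (not isolated)
Conditions: Ph3CBF4 (1.05 equiv), 2,6-di-tert-butyl-4-methylpyridine (0.2 equiv), CH2Cl2/MeCN, 4 Å MS, −20 → 0 °C; then Bu4NBr (1.5 equiv), 0 °C → rt; filtered and concentrated, used crude
Reagents that add atoms: tetrabutylammonium bromide, CCCC[N+](CCCC)(CCCC)CCCC.[Br-]
Why: The trityl cation removes the acetal hydride of 7, the only C–H flanked by two oxygens, to give the 2-aryl-1,3-benzodioxinium ion 8 and Ph3CH, and bromide then attacks the only sp3 carbon of the cation, the benzylic CH2 (SN2, or SN1-like through the para-hydroxybenzyl cation, with the same outcome), so the former acetal carbon becomes the C1' ester carbonyl and stays on the phenolic oxygen O4. The closest known reaction is the trityl-salt variant of the Hanessian–Hullar opening of benzylidene acetals of 1,3-diols to bromo benzoates. No ring is closed and no stereocentre is made, since the acetal centre is destroyed. The step needs site-selective hydride loss (acetal C–H over the benzylic OCH2 and the formyl C–H), which the two-oxygen stabilisation of ion 8 should secure, and opening to the aryl ester and not the benzyl ester, which is secured because bromide cannot substitute at the aryl C–O carbon and water is excluded so that no orthoester can collapse the other way. The free phenols should be tolerated because each is chelated or doubly flanked, neither ring has a free position for tritylation, and the hindered pyridine traps adventitious HBF4. The hindered C1' carbon is never acylated, because both of its C–O bonds come from the acetalization in step 4.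

Step 6
Reactants: 9 methyl 3-(bromomethyl)-4-[(3-formyl-4,6-dihydroxy-2,5-dimethylbenzoyl)oxy]-6-hydroxy-2,5-dimethylbenzoate
Product: 10 isopseudocyphellarin A, methyl 4-[(3-formyl-4,6-dihydroxy-2,5-dimethylbenzoyl)oxy]-6-hydroxy-2,3,5-trimethylbenzoate
Conditions: crude 9, Bu3SnH (2 equiv), Et3B (0.2 equiv), trace air, PhMe, 0 °C → rt
Reagents that add atoms: none
Why: Radical-chain reduction of a benzylic bromide (bromine abstraction by the stannyl radical, then hydrogen transfer from Bu3SnH to the benzylic radical) runs under neutral conditions at room temperature and should leave the formyl group, both esters and the phenols untouched.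

Compound list
1 | 2,5-dimethylresorcinol (2,5-dimethylbenzene-1,3-diol) | Cc1cc(O)c(C)c(O)c1 | starting material
2 | dichloromethyl methyl ether | COC(Cl)Cl | starting material
3 | 4,6-dihydroxy-2,5-dimethylbenzene-1,3-dicarbaldehyde | O=Cc1c(C)c(C=O)c(O)c(C)c1O | intermediate
4 | methyl 2,4-dihydroxy-3,6-dimethylbenzoate | COC(=O)c1c(C)cc(O)c(C)c1O | starting material
5 | methyl 5-formyl-2,4-dihydroxy-3,6-dimethylbenzoate | COC(=O)c1c(C)c(C=O)c(O)c(C)c1O | intermediate
6 | methyl 2,4-dihydroxy-5-(hydroxymethyl)-3,6-dimethylbenzoate | COC(=O)c1c(C)c(CO)c(O)c(C)c1O | intermediate
7 | methyl 2-(3-formyl-4,6-dihydroxy-2,5-dimethylphenyl)-7-hydroxy-5,8-dimethyl-4H-1,3-benzodioxine-6-carboxylate (racemic) | COC(=O)c1c(C)c2c(c(C)c1O)OC(c1c(C)c(C=O)c(O)c(C)c1O)OC2 | intermediate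
8 | 2-(3-formyl-4,6-dihydroxy-2,5-dimethylphenyl)-7-hydroxy-6-(methoxycarbonyl)-5,8-dimethyl-4H-1,3-benzodioxinium tetrafluoroborate (charge shared by O1, C2 and O3; not isolated) | COC(=O)c1c(C)c2C[O+]=C(c3c(C)c(C=O)c(O)c(C)c3O)Oc2c(C)c1O.F[B-](F)(F)F | intermediate
9 | methyl 3-(bromomethyl)-4-[(3-formyl-4,6-dihydroxy-2,5-dimethylbenzoyl)oxy]-6-hydroxy-2,5-dimethylbenzoate | COC(=O)c1c(C)c(CBr)c(OC(=O)c2c(C)c(C=O)c(O)c(C)c2O)c(C)c1O | intermediate
10 | isopseudocyphellarin A, methyl 4-[(3-formyl-4,6-dihydroxy-2,5-dimethylbenzoyl)oxy]-6-hydroxy-2,3,5-trimethylbenzoate | COC(=O)c1c(C)c(C)c(OC(=O)c2c(C)c(C=O)c(O)c(C)c2O)c(C)c1O | target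

Total step count: 6. Longest linear sequence: 5 steps (4 → 5 → 6 → 7 → 9 → 10, steps 2 to 6); step 1 supplies dialdehyde 3 for step 4.

Steps most likely to fail

1. Step 5. Hydride may be lost from the benzylic OCH2 instead of the acetal carbon. Liberated acid may ionise the para-hydroxybenzyl C–O bond and release the aldehyde. Ion 8 may also collapse through a quinone methide before bromide arrives. The fallback sets out from 3 and 6 and returns to the route at 10, making the ester by the classical depside acylation. Mono-oxidation of dialdehyde 3 with one equivalent of NaClO2 and sulfamic acid as chlorine scavenger (aqueous dioxane, 0 °C) is expected to give 3-formyl-4,6-dihydroxy-2,5-dimethylbenzoic acid F1, separable from recovered 3 and the diacid. Ionic hydrogenation of benzylic alcohol 6 (Et3SiH, TFA, CH2Cl2, 0 °C) should give methyl 2,4-dihydroxy-3,5,6-trimethylbenzoate F2. Condensation of F1 with F2 by trifluoroacetic anhydride in toluene at room temperature, through the mixed anhydride of the hindered acid, should acylate the unchelated 4-OH of F2 and give the target 10 directly.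

2. Step 4. The equilibrium may favour the chelated, doubly ortho-flanked aldehyde, and prolonged heating with acid may ionise the benzylic alcohol to a quinone methide that condenses with itself. The fallback sets out from 3 and returns at 7, replacing dehydrative condensation by acetal exchange. One formyl group of 3 is converted with HC(OMe)3 (1 equiv) and catalytic PPTS in MeOH at room temperature into 3-(dimethoxymethyl)-4,6-dihydroxy-2,5-dimethylbenzaldehyde F3, used crude. F3 is then exchanged with 6 (catalytic PPTS, CH2Cl2, 5 Å MS to absorb methanol, rt). The oxocarbenium ion then forms from the dimethyl acetal at room temperature without azeotropic water removal.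

3. Step 6. The para-hydroxybenzylic bromide may lose HBr to a quinone methide that oligomerises before hydrogen transfer, or stannyl-radical addition to the formyl group may stall the chain. The fallback sets out from 9 and returns at 10, replacing the radical chain by catalytic hydrogenolysis of the C–Br bond (H2, 1 atm, Pd/C, EtOAc, rt). This is a surface-mediated two-electron cleavage that needs neither tin nor initiator and should outrun reduction of the chelated formyl group. It makes no new compound (F0).

Further compounds
F1 | step 5 | 3-formyl-4,6-dihydroxy-2,5-dimethylbenzoic acid | O=Cc1c(C)c(C(=O)O)c(O)c(C)c1O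
F2 | step 5 | methyl 2,4-dihydroxy-3,5,6-trimethylbenzoate | COC(=O)c1c(C)c(C)c(O)c(C)c1O
F3 | step 4 | 3-(dimethoxymethyl)-4,6-dihydroxy-2,5-dimethylbenzaldehyde | COC(OC)c1c(C)c(C=O)c(O)c(C)c1O
F0 | step 6 | none | none
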